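With a small charge, I ask what a fixed amount held in solution costs me in yield.

- gamma: starting material 1.9 M; run made earlier
- flask: starting material 0.95 M; time 15 d
gamma run (percent of the starting material charged)

| time / h | target / % | isomer of the product / % |
|---|---|---|
| 2.50 | 61.2 | 17.9 |
| 8.00 | 80.1 | 10.3 |
| 12.0 | 86.3 | 5.3 |
| 20.0 | 93.2 | 4.5 |
| 30.0 | 92.1 | 3.8 |
| 40.0 | 94.8 | 2.6 |

(each reading ± 1 percentage point)
* at 15 d, what has stopped the reaction, if anything has (it is still moving / forward and back rates have come level)
* the target standing at 15 d, as a percentage of the starting material charged
* the isomer of the product standing at 15 d, as a percentage of the starting material charged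
* the third isomer standing at 15 d, as a percentage of the starting material charged
- for target the crystals are counted in
- as a solid, counted per litre of solution: crystals
- the numbers in the tables scatter by 1 percentage point (one standard deviation)
- reactions considered so far: starting material <-> target; starting material <-> isomer of the product; starting material <-> third isomer; starting material <-> dormant form; crystals <-> target
- the reaction counts as stopped when no species that holds the starting material changes by six tenths of a point or more over the second half of the time

In the gamma run, target stops climbing within the scatter from 20.0 h, and the flask runs far longer, so I expect forward and back rates to have come level in the flask. The last gamma reading then gives my first number: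

gamma charge × share not in target = 1.9 M × 5.20% = 0.0988 M

I call this the off-target pool, the molar amount of everything except target that stays dissolved beside the crystals, a mother-liquor loss. I assume it holds steady in molar terms while crystals stand. The flask has half the gamma charge, so the same pool costs a larger share:

target = whole charge − 0.0988 M / 0.95 M = 89.6%

isomer of the product = 2.6% × 1.9 M / 0.95 M = 0.0494 M / 0.95 M = 5.20%

The rest of the pool I split evenly among starting material, dormant form and third isomer, which gives third isomer 1.73%. The scatter of 1 percentage point doubles on this path.

The weak link is whether crystals stand in the flask at all. At 2.50 h, gamma shows target to isomer of the product as 3.42. Any early crystals push that reading up and an unfinished approach can pull it down, so I use it as a rough ratio in solution, not a bound: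

dissolved target = 3.42 × 0.0494 M = 0.169 M; saturated solution = 0.169 M + 0.0988 M = 0.268 M

The flask charge is well above that, so crystals should stand.

The forecast gives forward and back rates have come level, with target 92%, isomer of the product 4% and third isomer 2%, on the ground that “their percentages roughly double”.

The flask gives forward and back rates have come level, with target 90.3%, isomer of the product 4.55% and third isomer 2.07%.

    starting material ⇌ target (K = 8.40, k = 3.84 × 10⁻⁴ /s)
    starting material ⇌ isomer of the product (K = 2.42, k = 1.56 × 10⁻⁴ /s)
    starting material ⇌ third isomer (K = 1.10, k = 8.83 × 10⁻⁵ /s)
    starting material ⇌ dormant form (K = 0.640, k = 7.95 × 10⁻⁵ /s)
    crystals ⇌ target, rate k5*(cs5 - [target]) while solid is left; crystals form when [target] > cs5 (solubility = 0.150 M, k = 6.68 × 10⁻⁴ /s)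

Crystals, 74.5% of the flask's charge at 15.0 d, are part of why conversion of starting material is high: without the low solubility of target it falls from 98.1% to 92.6%. The flask's 9.70% outside target amounts to 0.0921 M. For the neighbour flask charged with 2.4 M, the gamma pool of 0.0988 M leaves 95.9% as target, and that neighbour stands at 96.2%.

The earlier runs and the new flask come from a simulation with made-up constants, and the scatter is random.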